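**Assumption:** the SMILES is read as (R) at the lactone carbinol carbon and Z at the ring alkylidene (side chain cis to the lactone C=O). Side-chain carbons are numbered C1′ (on the six-membered carbocycle) to C10′ (alkylidene carbon). (R)-α-Hydroxy-γ-butyrolactone (D-malic acid pool) and geranyl bromide are taken as bought.

## Retrosynthetic overview

1. The quinone is unveiled last by oxidative demethylation of the hydroquinone dimethyl ether 20.
2. The Z-alkylidene δ-lactone 20 comes from lactonisation of a δ-hydroxy (Z)-enoate, made by Ando-type Horner–Wadsworth–Emmons olefination of aldehyde 10 with phosphonate 17; the only stereocentre is bought in lactone 11.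
3. Aldehyde 10 comes from the key step, a Johnson–Claisen [3,3]-sigmatropic rearrangement of allylic alcohol 7 that forms the C8′–C9′ bond and the (E)-C6′=C7′ olefin.
4. Alcohol 7 comes from the terminal epoxide of geranyl arene 4, itself from ortho C-geranylation of 4-methoxy-2-methylphenol 1.
5. Ring order: the arene is bought, the lactone ring closes in step 13, the quinone ring appears in step 14.

## Route

**Step 1**
Reactants: 1 4-methoxy-2-methylphenol; 2 geranyl bromide [(2E)-1-bromo-3,7-dimethylocta-2,6-diene]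
Product: 3 2-[(2E)-3,7-dimethylocta-2,6-dien-1-yl]-4-methoxy-6-methylphenol
Conditions: NaH, PhMe, 0 °C → rt
Reagents that add atoms: none
Why: Ortho C-alkylation of a sodium phenoxide in a non-polar solvent (tight ion pair) puts the geranyl group on the only free ortho carbon by SN2 at the primary allylic bromide, keeping the E olefin.

**Step 2**
Reactants: 3 2-[(2E)-3,7-dimethylocta-2,6-dien-1-yl]-4-methoxy-6-methylphenol
Product: 4 1-[(2E)-3,7-dimethylocta-2,6-dien-1-yl]-2,5-dimethoxy-3-methylbenzene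
Conditions: MeI, K2CO3, acetone, reflux
Reagents that add atoms: iodomethane, CI
Why: Williamson O-methylation masks the phenol as the hydroquinone dimethyl ether so that the ring survives the bromohydrin, Claisen and base steps.

**Step 3**
Reactants: 4 1-[(2E)-3,7-dimethylocta-2,6-dien-1-yl]-2,5-dimethoxy-3-methylbenzene
Product: 6 2,2-dimethyl-3-[(3E)-5-(2,5-dimethoxy-3-methylphenyl)-3-methylpent-3-en-1-yl]oxirane (racemic), via bromohydrin 5 (not isolated)
Conditions: NBS, THF/H2O, 0 °C; then K2CO3, MeOH, rt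
Reagents that add atoms: water, O
Why: Van Tamelen terminal-selective bromohydrin formation (water opens the bromonium ion at the tertiary carbon) followed by base-induced ring closure gives the 6′,7′-epoxide; its stereocentre is racemic and is erased in step 5.

**Step 4**
Reactants: 6 2,2-dimethyl-3-[(3E)-5-(2,5-dimethoxy-3-methylphenyl)-3-methylpent-3-en-1-yl]oxirane
Product: 7 (6E)-8-(2,5-dimethoxy-3-methylphenyl)-2,6-dimethylocta-1,6-dien-3-ol (racemic)
Conditions: Al(Oi-Pr)3 (0.5 equiv), PhMe, 110 °C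
Reagents that add atoms: none
Why: Aluminium-alkoxide-promoted epoxide-to-allylic-alcohol isomerisation removes a methyl proton syn to the breaking tertiary C–O bond, giving the 2-methylene secondary alcohol needed for the Claisen step.

**Step 5 (key step)**
Reactants: 7 (6E)-8-(2,5-dimethoxy-3-methylphenyl)-2,6-dimethylocta-1,6-dien-3-ol
Product: 9 ethyl (4E,8E)-10-(2,5-dimethoxy-3-methylphenyl)-4,8-dimethyldeca-4,8-dienoate, via ketene acetal 8 (not isolated)
Conditions: MeC(OEt)3, EtCO2H (cat.), 140 °C, −EtOH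
Reagents that add atoms: triethyl orthoacetate, CC(OCC)(OCC)OCC
Why: Johnson–Claisen orthoester rearrangement, a [3,3]-sigmatropic shift through a chair transition state with the carbinol substituent equatorial, forms the C8′–C9′ bond and the (E)-C6′=C7′ trisubstituted olefin (typically ≥97:3) while erasing the racemic carbinol centre.

**Step 6**
Reactants: 9 ethyl (4E,8E)-10-(2,5-dimethoxy-3-methylphenyl)-4,8-dimethyldeca-4,8-dienoate
Product: 10 (4E,8E)-10-(2,5-dimethoxy-3-methylphenyl)-4,8-dimethyldeca-4,8-dienal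
Conditions: i-Bu2AlH, CH2Cl2, −78 °C
Reagents that add atoms: none
Why: Partial ester reduction stops at the tetrahedral aluminium hemiacetal at −78 °C and releases the aldehyde on work-up; the olefins and aryl ethers are inert.

**Step 7**
Reactants: 11 (R)-3-hydroxydihydrofuran-2(3H)-one [(R)-α-hydroxy-γ-butyrolactone]
Product: 12 (R)-3-[(tert-butyldimethylsilyl)oxy]dihydrofuran-2(3H)-one
Conditions: TBSCl, imidazole, DMF, rt
Reagents that add atoms: tert-butyldimethylsilyl chloride, CC(C)(C)[Si](C)(C)Cl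
Why: Standard silyl protection of the secondary alcohol; the bought (R) stereocentre is untouched.

**Step 8**
Reactants: 12 (R)-3-[(tert-butyldimethylsilyl)oxy]dihydrofuran-2(3H)-one
Product: 13 (R)-3-[(tert-butyldimethylsilyl)oxy]-5-hydroxypentan-2-one (in equilibrium with its cyclic hemiketal)
Conditions: MeLi (1.05 equiv), THF, −78 °C; aq. NH4Cl
Reagents that add atoms: methyllithium, [Li]C
Why: Mono-addition of an organolithium to a lactone stops at the stable lithium hemiketalate at −78 °C, giving the methyl ketone after a cold quench without touching the α-silyloxy stereocentre.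

**Step 9**
Reactants: 13 (R)-3-[(tert-butyldimethylsilyl)oxy]-5-hydroxypentan-2-one
Product: 14 (R)-3-[(tert-butyldimethylsilyl)oxy]-4-methylpent-4-en-1-ol
Conditions: Ph3PCH3Br, KOt-Bu (2.5 equiv each), THF, 0 °C → rt
Reagents that add atoms: methyltriphenylphosphonium bromide, C[P+](c1ccccc1)(c1ccccc1)c1ccccc1.[Br-]
Why: Wittig methylenation of the ketone tautomer of the hemiketal installs the isopropenyl group; the non-stabilised ylide at low temperature normally leaves the adjacent silyloxy centre intact.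

**Step 10**
Reactants: 14 (R)-3-[(tert-butyldimethylsilyl)oxy]-4-methylpent-4-en-1-ol
Product: 15 (R)-tert-butyl[(5-iodo-2-methylpent-1-en-3-yl)oxy]dimethylsilane
Conditions: I2, PPh3, imidazole, CH2Cl2, 0 °C
Reagents that add atoms: iodine, II
Why: Appel-type iodination converts the primary alcohol into the iodide by SN2 at a carbon remote from the stereocentre.

**Step 11**
Reactants: 15 (R)-tert-butyl[(5-iodo-2-methylpent-1-en-3-yl)oxy]dimethylsilane; 16 ethyl 2-(diphenoxyphosphoryl)acetate
Product: 17 ethyl (5R)-5-[(tert-butyldimethylsilyl)oxy]-2-(diphenoxyphosphoryl)-6-methylhept-6-enoate (about 1:1 at C2)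
Conditions: NaH, DMF, 0 → 50 °C
Reagents that add atoms: none
Why: C-alkylation of the sodium phosphonoacetate anion with the primary iodide (SN2) gives the α-substituted Ando reagent; the C2 centre is lost in step 12.

**Step 12**
Reactants: 10 (4E,8E)-10-(2,5-dimethoxy-3-methylphenyl)-4,8-dimethyldeca-4,8-dienal; 17 ethyl (5R)-5-[(tert-butyldimethylsilyl)oxy]-2-(diphenoxyphosphoryl)-6-methylhept-6-enoate
Product: 18 ethyl (2Z,6E,10E)-2-[(3R)-3-[(tert-butyldimethylsilyl)oxy]-4-methylpent-4-en-1-yl]-12-(2,5-dimethoxy-3-methylphenyl)-6,10-dimethyldodeca-2,6,10-trienoate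
Conditions: KOt-Bu, THF, −78 → 0 °C
Reagents that add atoms: none
Why: Ando-type Horner–Wadsworth–Emmons olefination, in which the diaryl phosphonate eliminates fast from the kinetically formed adduct, places the C9′ chain cis to the ester (Z); the minor E isomer is removed by chromatography.

**Step 13**
Reactants: 18 ethyl (2Z,6E,10E)-2-[(3R)-3-[(tert-butyldimethylsilyl)oxy]-4-methylpent-4-en-1-yl]-12-(2,5-dimethoxy-3-methylphenyl)-6,10-dimethyldodeca-2,6,10-trienoate
Product: 20 (3Z,6R)-3-[(4E,8E)-10-(2,5-dimethoxy-3-methylphenyl)-4,8-dimethyldeca-4,8-dien-1-ylidene]-6-(prop-1-en-2-yl)tetrahydro-2H-pyran-2-one, via hydroxy ester 19 (not isolated)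
Conditions: HF·pyridine, THF, 0 °C → rt; then PPTS (cat.), PhMe, 80 °C
Reagents that add atoms: none
Why: Fluoride desilylation followed by acid-catalysed 6-exo-trig lactonisation (intramolecular transesterification) closes the δ-lactone by acyl substitution, so the C–O bond at the stereocentre is never broken (R retained) and the Z alkene is unchanged.

**Step 14**
Reactants: 20 (3Z,6R)-3-[(4E,8E)-10-(2,5-dimethoxy-3-methylphenyl)-4,8-dimethyldeca-4,8-dien-1-ylidene]-6-(prop-1-en-2-yl)tetrahydro-2H-pyran-2-one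
Product: 21 CNP0305496.1, 2-methyl-6-{(2E,6E)-3,7-dimethyl-10-[(3Z,6R)-2-oxo-6-(prop-1-en-2-yl)tetrahydro-2H-pyran-3-ylidene]deca-2,6-dien-1-yl}cyclohexa-2,5-diene-1,4-dione
Conditions: (NH4)2Ce(NO3)6 (2.5 equiv), MeCN/H2O, 0 °C
Reagents that add atoms: water, O
Why: Oxidative demethylation of the p-dimethoxyarene by tetravalent cerium (two one-electron oxidations, water adding at the ipso carbons and methanol leaving) gives the 2-methyl-6-alkyl-1,4-benzoquinone without touching the olefins, the lactone or the stereocentre.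

## Compound list

1 | 4-methoxy-2-methylphenol | COc1ccc(O)c(C)c1 | starting material
2 | geranyl bromide, (2E)-1-bromo-3,7-dimethylocta-2,6-diene | CC(C)=CCC/C(C)=C/CBr | starting material
3 | 2-[(2E)-3,7-dimethylocta-2,6-dien-1-yl]-4-methoxy-6-methylphenol | COc1cc(C)c(O)c(C/C=C(\C)CCC=C(C)C)c1 | intermediate
4 | 1-[(2E)-3,7-dimethylocta-2,6-dien-1-yl]-2,5-dimethoxy-3-methylbenzene | COc1cc(C)c(OC)c(C/C=C(\C)CCC=C(C)C)c1 | intermediate
5 | (6E)-3-bromo-8-(2,5-dimethoxy-3-methylphenyl)-2,6-dimethyloct-6-en-2-ol (racemic bromohydrin, not isolated) | COc1cc(C)c(OC)c(C/C=C(\C)CCC(Br)C(C)(C)O)c1 | intermediate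
6 | 2,2-dimethyl-3-[(3E)-5-(2,5-dimethoxy-3-methylphenyl)-3-methylpent-3-en-1-yl]oxirane (racemic) | COc1cc(C)c(OC)c(C/C=C(\C)CCC2OC2(C)C)c1 | intermediate
7 | (6E)-8-(2,5-dimethoxy-3-methylphenyl)-2,6-dimethylocta-1,6-dien-3-ol (racemic) | COc1cc(C)c(OC)c(C/C=C(\C)CCC(O)C(C)=C)c1 | intermediate
8 | (6E)-8-(2,5-dimethoxy-3-methylphenyl)-3-[(1-ethoxyethenyl)oxy]-2,6-dimethylocta-1,6-diene (ketene acetal, not isolated) | COc1cc(C)c(OC)c(C/C=C(\C)CCC(OC(=C)OCC)C(C)=C)c1 | intermediate
9 | ethyl (4E,8E)-10-(2,5-dimethoxy-3-methylphenyl)-4,8-dimethyldeca-4,8-dienoate | CCOC(=O)CC/C(C)=C/CC/C(C)=C/Cc1cc(OC)cc(C)c1OC | intermediate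
10 | (4E,8E)-10-(2,5-dimethoxy-3-methylphenyl)-4,8-dimethyldeca-4,8-dienal | O=CCC/C(C)=C/CC/C(C)=C/Cc1cc(OC)cc(C)c1OC | intermediate
11 | (R)-3-hydroxydihydrofuran-2(3H)-one | O[C@@H]1CCOC1=O | starting material
12 | (R)-3-[(tert-butyldimethylsilyl)oxy]dihydrofuran-2(3H)-one | CC(C)(C)[Si](C)(C)O[C@@H]1CCOC1=O | intermediate
13 | (R)-3-[(tert-butyldimethylsilyl)oxy]-5-hydroxypentan-2-one | CC(=O)[C@H](O[Si](C)(C)C(C)(C)C)CCO | intermediate
14 | (R)-3-[(tert-butyldimethylsilyl)oxy]-4-methylpent-4-en-1-ol | C=C(C)[C@H](O[Si](C)(C)C(C)(C)C)CCO | intermediate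
15 | (R)-tert-butyl[(5-iodo-2-methylpent-1-en-3-yl)oxy]dimethylsilane | C=C(C)[C@H](O[Si](C)(C)C(C)(C)C)CCI | intermediate
16 | ethyl 2-(diphenoxyphosphoryl)acetate | CCOC(=O)CP(=O)(Oc1ccccc1)Oc1ccccc1 | starting material
17 | ethyl (5R)-5-[(tert-butyldimethylsilyl)oxy]-2-(diphenoxyphosphoryl)-6-methylhept-6-enoate | CCOC(=O)C(CC[C@@H](O[Si](C)(C)C(C)(C)C)C(C)=C)P(=O)(Oc1ccccc1)Oc1ccccc1 | intermediate
18 | ethyl (2Z,6E,10E)-2-[(3R)-3-[(tert-butyldimethylsilyl)oxy]-4-methylpent-4-en-1-yl]-12-(2,5-dimethoxy-3-methylphenyl)-6,10-dimethyldodeca-2,6,10-trienoate | CCOC(=O)/C(CC[C@@H](O[Si](C)(C)C(C)(C)C)C(C)=C)=C\CC/C(C)=C/CC/C(C)=C/Cc1cc(OC)cc(C)c1OC | intermediate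
19 | ethyl (2Z,6E,10E)-2-[(3R)-3-hydroxy-4-methylpent-4-en-1-yl]-12-(2,5-dimethoxy-3-methylphenyl)-6,10-dimethyldodeca-2,6,10-trienoate (not isolated) | CCOC(=O)/C(CC[C@@H](O)C(C)=C)=C\CC/C(C)=C/CC/C(C)=C/Cc1cc(OC)cc(C)c1OC | intermediate
20 | (3Z,6R)-3-[(4E,8E)-10-(2,5-dimethoxy-3-methylphenyl)-4,8-dimethyldeca-4,8-dien-1-ylidene]-6-(prop-1-en-2-yl)tetrahydro-2H-pyran-2-one | C=C(C)[C@H]1CC/C(=C/CC/C(C)=C/CC/C(C)=C/Cc2cc(OC)cc(C)c2OC)C(=O)O1 | intermediate
21 | CNP0305496.1 | C=C(C)[C@H]1CC/C(=C/CC/C(C)=C/CC/C(C)=C/CC2=CC(=O)C=C(C)C2=O)C(=O)O1 | target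

## Summary

Total step count: 14.
Longest linear sequence: 9 steps (steps 1–6, then 12–14, from phenol 1); the phosphonate branch is 5 steps (7–11).

**Steps most likely to fail, each with a fallback**

Step 1 (C- versus O-alkylation of the phenoxide; the aryl geranyl ether may dominate). The fallback sets out from 1 and comes back at 4. Phenol 1 is brominated at its only free ortho position (NBS, MeCN, 0 °C) to 2-bromo-4-methoxy-6-methylphenol F1, which is O-methylated (MeI, K2CO3) to 1-bromo-2,5-dimethoxy-3-methylbenzene F2. Halogen–lithium exchange (n-BuLi, THF, −78 °C) gives (2,5-dimethoxy-3-methylphenyl)lithium F3, which is coupled with geranyl bromide 2 in the presence of CuBr·SMe2 to give 4 directly. This replaces the ambident phenoxide by a regiodefined aryl–metal/allyl bromide coupling.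

Step 3 (the arene may be ring-brominated by NBS, and the 2′,3′-olefin competes with the terminal one; step 4 then depends on it). The fallback sets out from 4 and comes back at 7, bypassing epoxide 6. Schenck ene photooxygenation of 4 (O2, tetraphenylporphyrin, visible light, CH2Cl2, 0 °C, run to partial conversion) gives (6E)-8-(2,5-dimethoxy-3-methylphenyl)-3-hydroperoxy-2,6-dimethylocta-1,6-diene F4, which is reduced in the same flask with PPh3 to allylic alcohol 7. The tertiary regioisomer and products from the inner olefin are removed by chromatography, so the yield is lower.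

Step 12 (Z selectivity and reactivity of the α-branched phosphonate 17; the alkylation in step 11 feeds it). The fallback sets out from 10 (with iodide 15) and comes back at 18, so phosphonate 17 is not needed. Aldehyde 10 is condensed with the known reagent ethyl bromo[bis(2,2,2-trifluoroethoxy)phosphoryl]acetate (KOt-Bu, 18-crown-6, THF, −78 °C), which gives selectively ethyl (2E,6E,10E)-2-bromo-12-(2,5-dimethoxy-3-methylphenyl)-6,10-dimethyldodeca-2,6,10-trienoate F5, with the chain cis to the ester. Iodide 15 is converted with zinc dust and LiCl in THF into [(3R)-3-[(tert-butyldimethylsilyl)oxy]-4-methylpent-4-en-1-yl]zinc iodide F6. Negishi coupling of F5 with F6 (Pd(PPh3)4, a zerovalent palladium catalyst, THF, 50 °C) proceeds with retention of olefin geometry and gives 18. The C3–C4 bond is thus made by sp2–sp3 cross-coupling instead of by olefination with a pre-alkylated phosphonate.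

## Further compounds

F1 | step 1 | 2-bromo-4-methoxy-6-methylphenol | COc1cc(C)c(O)c(Br)c1
F2 | step 1 | 1-bromo-2,5-dimethoxy-3-methylbenzene | COc1cc(C)c(OC)c(Br)c1
F3 | step 1 | (2,5-dimethoxy-3-methylphenyl)lithium | [Li]c1cc(OC)cc(C)c1OC
F4 | step 3 | (6E)-8-(2,5-dimethoxy-3-methylphenyl)-3-hydroperoxy-2,6-dimethylocta-1,6-diene | COc1cc(C)c(OC)c(C/C=C(\C)CCC(OO)C(C)=C)c1
F5 | step 12 | ethyl (2E,6E,10E)-2-bromo-12-(2,5-dimethoxy-3-methylphenyl)-6,10-dimethyldodeca-2,6,10-trienoate | CCOC(=O)/C(Br)=C\CC/C(C)=C/CC/C(C)=C/Cc1cc(OC)cc(C)c1OC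
F6 | step 12 | [(3R)-3-[(tert-butyldimethylsilyl)oxy]-4-methylpent-4-en-1-yl]zinc iodide | C=C(C)[C@H](O[Si](C)(C)C(C)(C)C)CC[Zn]I
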